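**Strategy.** Numbering: C1 (CHO), C2, C3 (CH2OH), C4, C5, ring C6–C11, side chain from C12. The cyclohexane is a disguised [4+2] adduct: C8=C9–C10(O)=C11 is a 2-oxy-diene and C6=C7 a cis-dienophile, exploiting the 1,4 relation of carbinol C10 and alkylidene C7. Both partners are temporary rings: a 5-vinyl-2,3-dihydrofuran (O–C13–C12–C11=C10, locking enol ether geometry and masking the C10 ketone and C13 handle) and cyclohepta-2,6-dienone (ring C1–C7), whose later C1–C3 cleavage releases hydroxypropyl arm and enal with ring-fixed geometry. One catalytic asymmetric Diels–Alder reaction forms C7–C8 and C6–C11 and sets C6 and quaternary C11.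

Key step: step 4

**Remarks**
- All locants and stereodescriptors of the ring carbons (C1–C13) refer to the target numbering given above.
- Assumption: the (S)-oxazaborolidinium catalyst is taken to deliver the (6S,11S) adduct according to the usual carbonyl-coordination model; if the opposite sense is found, the (R)-catalyst is used.
- Hydroxy ketone 11 is expected to equilibrate with its five-membered cyclic hemiketal; the open form is drawn.
- Starting materials 1, 5, 17 and 23 and all reagents are commercial.

**Route**

Step 1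
Reactants: 1 α-methyl-γ-butyrolactone (racemic)
Product: 3 3-methyl-4,5-dihydrofuran-2-yl diphenyl phosphate, via potassium lactone enolate 2 (not isolated)
Conditions: KN(SiMe3)2, (PhO)2P(O)Cl, THF–HMPA, −78 °C
Reagents that add atoms: diphenyl chlorophosphate, O=P(Cl)(Oc1ccccc1)Oc1ccccc1
Why: O-phosphorylation of a lactone enolate (ketene acetal phosphate formation) turns the lactone into a cross-coupling partner; the stereocentre of 1 becomes sp2, so the racemate suffices.

Step 2
Reactants: 3 3-methyl-4,5-dihydrofuran-2-yl diphenyl phosphate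
Product: 4 5-ethenyl-4-methyl-2,3-dihydrofuran
Conditions: CH2=CHSnBu3, Pd(PPh3)4 (5 mol%), LiCl, THF, 65 °C
Reagents that add atoms: tributyl(vinyl)stannane, C=C[Sn](CCCC)(CCCC)CCCC
Why: Stille coupling of cyclic ketene acetal phosphates with vinylstannanes is an established route to 2-vinyl cyclic enol ethers; the ring holds O and C12 cis on C10=C11, so the diene terminus C11 has one fixed geometry.

Step 3
Reactants: 5 cycloheptanone
Product: 6 cyclohepta-2,6-dien-1-one
Conditions: IBX (2.5 equiv), DMSO–PhF, 70 °C
Reagents that add atoms: none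
Why: IBX dehydrogenation of ketones through the enol introduces α,β-unsaturation on both sides of cycloheptanone, and the seven-membered dienone cannot aromatise.

Step 4
Reactants: 4 5-ethenyl-4-methyl-2,3-dihydrofuran; 6 cyclohepta-2,6-dien-1-one
Product: 7 tricyclic enol ether enone (6S,7S,11S)
Conditions: (S)-B-(o-tolyl)oxazaborolidine from α,α-diphenylprolinol (20 mol%), HNTf2 (18 mol%), 6 (2 equiv), CH2Cl2, −78 → −40 °C; Et3N quench
Reagents that add atoms: none
Why: The N-protonated oxazaborolidine binds the dienone carbonyl and lowers the LUMO of C6=C7, while the HOMO of the 2-alkoxy-diene is largest at C11, so a concerted but asynchronous [4+2] cycloaddition starts with C11–C6 bonding (enol-ether carbon to enone β-carbon) and finishes with C8–C7, which fixes the 1,4 relation of C10–O and C2=O. The closest known reaction types are cationic oxazaborolidine-catalysed Diels–Alder reactions of 2-oxy-1,3-dienes with cyclic enones and Diels–Alder reactions of lactone-derived 2-vinyl cyclic enol ethers. The cyclohexene ring C6–C11 is closed by suprafacial [4π+2π] union of the diene termini C8 and C11 with C7 and C6, the dihydrofuran and cycloheptenone rings being carried in unchanged. C11 is set by the ring-locked diene geometry (C12 outside, CH3 inside) combined with the endo transition state, which puts C12 cis to C5 and the C11 methyl cis to H-6; the exo mode is further disfavoured because it would press C5 against the inside methyl. C6 (and with it the absolute configuration of C11) is set by the catalyst, which differentiates the enantiotopic faces of the symmetric dienone, whereas C7 is formed cis to H-6 but is erased in step 5. The step needs para regioselectivity (secured by the polarisation of both partners), endo and enantiofacial selectivity (catalyst and diene geometry) and mono-addition (excess 6; the adduct enone is α′-branched and less reactive).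

Step 5
Reactants: 7 tricyclic enol ether enone
Product: 9 dienyl triflate (C7=C2(OTf)–C1=C3), via potassium dienolate 8 (not isolated)
Conditions: KN(SiMe3)2, THF, −78 °C; PhNTf2
Reagents that add atoms: N-phenyl-bis(trifluoromethanesulfonimide), O=S(=O)(N(c1ccccc1)S(=O)(=O)C(F)(F)F)C(F)(F)F
Why: Kinetic deprotonation of the enone can only occur at the α′ methine C7–H (C1 is vinylic), and O-triflation of the cross-conjugated dienolate is routine enol triflate formation; the C7 stereocentre is erased on purpose.

Step 6
Reactants: 9 dienyl triflate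
Product: 10 methyl diene (C7=C2(CH3)–C1=C3)
Conditions: MeMgBr, Fe(acac)3 (5 mol%), THF–NMP, −30 °C
Reagents that add atoms: methylmagnesium bromide, C[Mg]Br
Why: Fe(acac)3-catalysed Kumada-type coupling of alkenyl triflates with MeMgBr is fast at low temperature and tolerates the enol ether; the C2 methyl sits on an endocyclic alkene whose geometry the ring fixes.

Step 7
Reactants: 10 methyl diene
Product: 11 γ-hydroxy ketone
Conditions: (CO2H)2 (cat.), THF–H2O, 0 °C → rt
Reagents that add atoms: water, O
Why: Acid-catalysed enol ether hydrolysis (C9 protonation, hydration of the oxocarbenium ion, hemiketal opening) is far faster than protonation of the diene and releases the C10 ketone and the C13 alcohol.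

Step 8
Reactants: 11 γ-hydroxy ketone
Product: 12 γ-iodo ketone
Conditions: I2, PPh3, imidazole, CH2Cl2, 0 °C
Reagents that add atoms: iodine, II
Why: Appel iodination of the primary alcohol through the open keto form; the halide is installed while C10 is still a ketone, so no C10 alkoxide can close a tetrahydrofuran onto C13.

Step 9
Reactants: 12 γ-iodo ketone
Product: 14 keto dialdehyde with (Z)-enal, via cis-diol 13 (not isolated)
Conditions: OsO4 (2 mol%), NaIO4, 2,6-lutidine, dioxane–H2O, rt
Reagents that add atoms: osmium tetroxide, O=[Os](=O)(=O)=O; sodium periodate, [Na+].[O-]I(=O)(=O)=O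
Why: Lemieux–Johnson oxidation: OsO4 dihydroxylates the accessible cis-disubstituted C1=C3 alkene much faster than the tetrasubstituted C2=C7 alkene and periodate cleaves the diol; because C1 and C6 were joined through the seven-membered ring, the formyl group emerges cis to C6 without any selectivity issue.

Step 10
Reactants: 14 keto dialdehyde
Product: 15 keto diol
Conditions: NaBH4, MeOH–CH2Cl2, −78 °C
Reagents that add atoms: none
Why: Chemoselective borohydride reduction: at low temperature the saturated aldehyde and the enal (1,2-mode, β-carbon fully substituted) are reduced while the hindered α-quaternary ketone is not.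

Step 11
Reactants: 15 keto diol
Product: 16 bis-silyl ether
Conditions: TBSCl, imidazole, DMF, 0 °C → rt
Reagents that add atoms: tert-butyldimethylsilyl chloride, C[Si](C)(Cl)C(C)(C)C
Why: Standard silylation masks the two primary alcohols for the organometallic steps.

Step 12
Reactants: 17 5-bromo-2-methylpent-2-ene
Product: 18 6-methylhept-5-en-1-yne
Conditions: LiC≡CH·H2N(CH2)2NH2, DMSO, 10 °C → rt
Reagents that add atoms: lithium acetylide (ethylenediamine complex), [Li]C#C
Why: SN2 alkylation of lithium acetylide by the primary homoallylic bromide in DMSO.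

Step 13
Reactants: 18 6-methylhept-5-en-1-yne
Product: 20 (1E)-1-iodo-2,6-dimethylhepta-1,5-diene, via alkenylalane 19 (not isolated)
Conditions: AlMe3, Cp2ZrCl2 (20 mol%), CH2Cl2, 0 °C → rt; I2, THF, −30 °C
Reagents that add atoms: trimethylaluminium, C[Al](C)C; iodine, II
Why: Negishi zirconium-catalysed carboalumination adds CH3 and Al syn across the terminal alkyne with CH3 at the internal carbon, and iodinolysis with retention gives the E iodoalkene.

Step 14
Reactants: 20 (1E)-1-iodo-2,6-dimethylhepta-1,5-diene
Product: 21 (2E,6E)-7-iodo-2,6-dimethylhepta-2,6-dien-1-ol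
Conditions: SeO2 (0.3 equiv), t-BuOOH, CH2Cl2, 0 °C → rt
Reagents that add atoms: selenium dioxide, O=[Se]=O; tert-butyl hydroperoxide, CC(C)(C)OO
Why: SeO2/t-BuOOH allylic oxidation (ene reaction, then [2,3]-shift) hydroxylates the E methyl group of the electron-rich trisubstituted alkene selectively, the iodoalkene being deactivated.

Step 15
Reactants: 21 (2E,6E)-7-iodo-2,6-dimethylhepta-2,6-dien-1-ol
Product: 22 (1E,5E)-7-bromo-1-iodo-2,6-dimethylhepta-1,5-diene
Conditions: CBr4, PPh3, CH2Cl2, 0 °C
Reagents that add atoms: carbon tetrabromide, BrC(Br)(Br)Br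
Why: Appel bromination converts the primary allylic alcohol into the bromide without allylic transposition.

Step 16
Reactants: 22 (1E,5E)-7-bromo-1-iodo-2,6-dimethylhepta-1,5-diene; 23 3-methylbutan-2-one
Product: 25 (6E,10E)-11-iodo-2,6,10-trimethylundeca-6,10-dien-3-one, via lithium enolate 24 (not isolated)
Conditions: LiN(i-Pr)2, THF, −78 °C; then 22, −78 → 0 °C
Reagents that add atoms: none
Why: LiN(i-Pr)2 deprotonates the methyl side of 23 under kinetic control and the enolate is alkylated by the reactive allylic bromide in an SN2 reaction.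

Step 17
Reactants: 25 (6E,10E)-11-iodo-2,6,10-trimethylundeca-6,10-dien-3-one
Product: 26 (1E,5E)-1-iodo-2,6,10-trimethyl-9-methylideneundeca-1,5-diene
Conditions: Ph3PCH3Br, KOt-Bu, THF, 0 °C → rt
Reagents that add atoms: methyltriphenylphosphonium bromide, C[P+](c1ccccc1)(c1ccccc1)c1ccccc1.[Br-]
Why: Wittig methylenation of the ketone installs the 1,1-disubstituted alkene; no stereochemical issue arises.

Step 18
Reactants: 16 bis-silyl ether; 26 (1E,5E)-1-iodo-2,6,10-trimethyl-9-methylideneundeca-1,5-diene
Product: 28 coupled ketone, via alkylzinc iodide 27 (not isolated)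
Conditions: Zn dust, LiCl, THF, 40 °C; then 26, PdCl2(dppf) (5 mol%), THF–DMA, 45 °C
Reagents that add atoms: none
Why: Negishi coupling: zinc insertion into the primary iodide tolerates the ketone and silyl ethers, and palladium-catalysed coupling with the alkenyl iodide forms C13–C14 with retention of the E geometry.

Step 19
Reactants: 28 coupled ketone
Product: 29 tertiary alcohol (10R)
Conditions: MeMgBr, CeCl3, THF, −78 °C
Reagents that add atoms: methylmagnesium bromide, C[Mg]Br
Why: Substrate-controlled 1,2-addition: the organocerium reagent adds without enolisation from the face syn to the C11 methyl (equatorial attack), the other face being blocked by the axial C6 chain and the C12 chain, which places the C10 methyl cis to the C11 methyl and the OH cis to both chains.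

Step 20
Reactants: 29 tertiary alcohol
Product: 30 triol
Conditions: Bu4NF, THF, 0 °C → rt
Reagents that add atoms: none
Why: Fluoride cleaves both primary silyl ethers; the tertiary alcohol and the alkenes are inert.

Step 21
Reactants: 30 triol
Product: 31 target CNP0226600.1
Conditions: MnO2, CH2Cl2, rt
Reagents that add atoms: none
Why: MnO2 oxidises only the allylic primary alcohol to the enal, leaving the saturated primary and the tertiary alcohol untouched, and the tetrasubstituted alkene geometry is retained.

**Compound list**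

1 | α-methyl-γ-butyrolactone (3-methyloxolan-2-one, racemic) | CC1CCOC1=O | starting material
2 | potassium 3-methyl-4,5-dihydrofuran-2-olate (lactone enolate) | CC1=C([O-])OCC1.[K+] | intermediate
3 | 3-methyl-4,5-dihydrofuran-2-yl diphenyl phosphate | CC1=C(OP(=O)(Oc2ccccc2)Oc2ccccc2)OCC1 | intermediate
4 | 5-ethenyl-4-methyl-2,3-dihydrofuran | CC1=C(C=C)OCC1 | intermediate
5 | cycloheptanone | O=C1CCCCCC1 | starting material
6 | cyclohepta-2,6-dien-1-one | O=C1C=CCCC=C1 | intermediate
7 | (6S,7S,11S) Diels–Alder adduct: dihydrofuran (O–C13–C12–C11–C10) fused to cyclohexene C6–C11 (C9=C10 enol ether), fused at C6–C7 to a cyclohept-2-enone (C2=O, C1=C3); C11-CH3, H-6 and H-7 all cis | C[C@@]12CCOC1=CC[C@H]1[C@@H]2CCC=CC1=O | intermediate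
8 | potassium cross-conjugated dienolate of 7 (C7=C2–O⁻, C1=C3) | C[C@@]12CCOC1=CCC1=C([O-])C=CCC[C@@H]12.[K+] | intermediate
9 | (6S,11S) dienyl triflate, C7=C2(OTf)–C1=C3 | C[C@@]12CCOC1=CCC1=C(OS(=O)(=O)C(F)(F)F)C=CCC[C@@H]12 | intermediate
10 | (6S,11S) methyl diene, C7=C2(CH3)–C1=C3, enol ether C9=C10 intact | C[C@@]12CCOC1=CCC1=C(C)C=CCC[C@@H]12 | intermediate
11 | (4S,4aS)-4-(2-hydroxyethyl)-4,9-dimethyl-1,2,4,4a,5,6-hexahydro-3H-benzo[7]annulen-3-one | OCC[C@]1(C)C(=O)CCC2=C(C)C=CCC[C@H]12 | intermediate
12 | (4S,4aS)-4-(2-iodoethyl)-4,9-dimethyl-1,2,4,4a,5,6-hexahydro-3H-benzo[7]annulen-3-one | ICC[C@]1(C)C(=O)CCC2=C(C)C=CCC[C@H]12 | intermediate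
13 | cis-diol of 12 at C1 and C3 (one face drawn; either is cleaved to 14) | ICC[C@]1(C)C(=O)CCC2=C(C)[C@@H](O)[C@@H](O)CC[C@H]12 | intermediate
14 | (2Z)-2-[(2S,3S)-3-(2-iodoethyl)-3-methyl-4-oxo-2-(3-oxopropyl)cyclohexylidene]propanal | ICC[C@]1(C)C(=O)CC/C(=C(\C)C=O)[C@@H]1CCC=O | intermediate
15 | (2S,3S,4Z)-4-(1-hydroxypropan-2-ylidene)-3-(3-hydroxypropyl)-2-(2-iodoethyl)-2-methylcyclohexan-1-one | ICC[C@]1(C)C(=O)CC/C(=C(\C)CO)[C@@H]1CCCO | intermediate
16 | bis(tert-butyldimethylsilyl) ether of 15 | ICC[C@]1(C)C(=O)CC/C(=C(\C)CO[Si](C)(C)C(C)(C)C)[C@@H]1CCCO[Si](C)(C)C(C)(C)C | intermediate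
17 | 5-bromo-2-methylpent-2-ene | CC(C)=CCCBr | starting material
18 | 6-methylhept-5-en-1-yne | C#CCCC=C(C)C | intermediate
19 | [(1E)-2,6-dimethylhepta-1,5-dien-1-yl]dimethylalane | C[Al](C)/C=C(\C)CCC=C(C)C | intermediate
20 | (1E)-1-iodo-2,6-dimethylhepta-1,5-diene | I/C=C(\C)CCC=C(C)C | intermediate
21 | (2E,6E)-7-iodo-2,6-dimethylhepta-2,6-dien-1-ol | I/C=C(\C)CC/C=C(\C)CO | intermediate
22 | (1E,5E)-7-bromo-1-iodo-2,6-dimethylhepta-1,5-diene | I/C=C(\C)CC/C=C(\C)CBr | intermediate
23 | 3-methylbutan-2-one | CC(=O)C(C)C | starting material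
24 | lithium 3-methylbut-1-en-2-olate | [Li]OC(=C)C(C)C | intermediate
25 | (6E,10E)-11-iodo-2,6,10-trimethylundeca-6,10-dien-3-one | I/C=C(\C)CC/C=C(\C)CCC(=O)C(C)C | intermediate
26 | (1E,5E)-1-iodo-2,6,10-trimethyl-9-methylideneundeca-1,5-diene | I/C=C(\C)CC/C=C(\C)CCC(=C)C(C)C | intermediate
27 | alkylzinc iodide from 16 (C13–ZnI) | I[Zn]CC[C@]1(C)C(=O)CC/C(=C(\C)CO[Si](C)(C)C(C)(C)C)[C@@H]1CCCO[Si](C)(C)C(C)(C)C | intermediate
28 | (2S,3S,4Z)-4-[1-(tert-butyldimethylsilyloxy)propan-2-ylidene]-3-[3-(tert-butyldimethylsilyloxy)propyl]-2-methyl-2-[(3E,7E)-4,8,12-trimethyl-11-methylidenetrideca-3,7-dien-1-yl]cyclohexan-1-one | C=C(CC/C(C)=C/CC/C(C)=C/CC[C@]1(C)C(=O)CC/C(=C(\C)CO[Si](C)(C)C(C)(C)C)[C@@H]1CCCO[Si](C)(C)C(C)(C)C)C(C)C | intermediate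
29 | (1R,2S,3S,4Z)-4-[1-(tert-butyldimethylsilyloxy)propan-2-ylidene]-3-[3-(tert-butyldimethylsilyloxy)propyl]-1,2-dimethyl-2-[(3E,7E)-4,8,12-trimethyl-11-methylidenetrideca-3,7-dien-1-yl]cyclohexan-1-ol | C=C(CC/C(C)=C/CC/C(C)=C/CC[C@]1(C)[C@](C)(O)CC/C(=C(\C)CO[Si](C)(C)C(C)(C)C)[C@@H]1CCCO[Si](C)(C)C(C)(C)C)C(C)C | intermediate
30 | (1R,2S,3S,4Z)-4-(1-hydroxypropan-2-ylidene)-3-(3-hydroxypropyl)-1,2-dimethyl-2-[(3E,7E)-4,8,12-trimethyl-11-methylidenetrideca-3,7-dien-1-yl]cyclohexan-1-ol | C=C(CC/C(C)=C/CC/C(C)=C/CC[C@]1(C)[C@](C)(O)CC/C(=C(\C)CO)[C@@H]1CCCO)C(C)C | intermediate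
31 | (2Z)-2-[(2S,3S,4R)-4-hydroxy-2-(3-hydroxypropyl)-3,4-dimethyl-3-[(3E,7E)-4,8,12-trimethyl-11-methylidenetrideca-3,7-dien-1-yl]cyclohexylidene]propanal (CNP0226600.1) | C=C(CC/C(C)=C/CC/C(C)=C/CC[C@@]1(C)[C@@H](CCCO)/C(=C(/C)C=O)CC[C@@]1(C)O)C(C)C | target

**Step count**
Total: 21 steps. Longest linear sequence: 14 steps (steps 1, 2, 4–11, 18–21).

**Steps most likely to fail**

1. Step 4 (key step). The fully substituted diene terminus may react so slowly that acid-induced oligomerisation of the enol ether diene competes, or the endo and enantiofacial discrimination by the monodentate boron catalyst may be insufficient. The fallback sets out from 6 and 4 and comes back at 7; it uses a doubly activated dienophile bound in a two-point fashion. Dienone 6 is α-iodinated (I2, pyridine, CH2Cl2) to 2-iodocyclohepta-2,6-dien-1-one F1, which is methoxycarbonylated (CO, MeOH, Pd(OAc)2, PPh3, Et3N) to methyl 7-oxocyclohepta-1,5-diene-1-carboxylate F2. This β-keto ester chelates Cu(OTf)2–(S,S)-tert-butyl-bisoxazoline (ligand antipode chosen for 6R,11S) and should react with 4 at its ester-bearing alkene under much milder conditions to give the angular methyl ester adduct F3. Krapcho demethoxycarbonylation (LiCl, wet DMSO, 130 °C) then gives 7; the configuration formed at C7 is irrelevant because step 5 erases it.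

2. Step 19. Facial selectivity of the methyl addition at the hindered α-quaternary ketone may be poor, or enolisation may outrun addition. The fallback runs from 28 to 29. A Corey–Chaykovsky reaction with dimethylsulfoxonium methylide (Me3S(O)I, NaH, DMSO) adds reversibly and should give the thermodynamically preferred spiro-epoxide F4 with the new C–C bond equatorial, that is, CH2 cis to the C11 methyl. Hydride opening at the CH2 terminus (LiBHEt3, THF, 0 °C) then gives 29.

3. Step 18. Zinc insertion may be sluggish, or the alkylzinc may be protonated or undergo β-hydride pathways before coupling. The fallback goes from 16 and 26 directly to 28: a nickel-catalysed reductive cross-electrophile coupling (NiBr2·glyme, 4,4′-di-tert-butyl-2,2′-bipyridine, Mn powder, NaI, DMA, rt) joins the alkyl iodide and the alkenyl iodide without a preformed organometallic. This fallback makes no new compound (F0).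

**Further compounds**
F1 | step 4 | 2-iodocyclohepta-2,6-dien-1-one | O=C1C(I)=CCCC=C1
F2 | step 4 | methyl 7-oxocyclohepta-1,5-diene-1-carboxylate | COC(=O)C1=CCCC=CC1=O
F3 | step 4 | angular methyl ester adduct (7 with CO2CH3 in place of H-7; 6R,11S) | C[C@@]12CCOC1=CC[C@@]1(C(=O)OC)[C@@H]2CCC=CC1=O
F0 | step 18 | none | none
F4 | step 19 | spiro-epoxide of 28 at C10 (CH2 cis to the C11 methyl) | C=C(CC/C(C)=C/CC/C(C)=C/CC[C@]1(C)[C@@]2(CO2)CC/C(=C(\C)CO[Si](C)(C)C(C)(C)C)[C@@H]1CCCO[Si](C)(C)C(C)(C)C)C(C)C
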